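Readings and results come from a simulation with constants of no real substance, noise included.

Slowness in Friday's and Wednesday's flasks sits at the start and at the end, with a quick stretch between them.

| flask | substrate | partner | time |
|---|---|---|---|
| Friday's | 80.0 mM | 64.0 mM |  |
| Sunday's | 40.0 mM | 24.0 mM |  |
| Wednesday's | 80.0 mM | 130 mM |  |
| Monday's | 240 mM | 64.0 mM |  |
| Saturday's | 80.0 mM | 420 mM | 95 min |

- Friday's run (time / min: [target] / mM): 19: 0.83; 38: 9.48; 57: 22.58; 76: 28.38; 95: 30.13
- Sunday's run (time / min: [target] / mM): 19: 0; 38: 0.50; 57: 0.46; 76: 0.45; 95: 0.72
- Wednesday's run (time / min: [target] / mM): 19: 5.03; 38: 39.01; 57: 45.46; 76: 45.65; 95: 45.88
- Monday's run (time / min: [target] / mM): 19: 60.26; 38: 63.87; 57: 64.22; 76: 64.20; 95: 63.70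

(readings scatter by 0.2 mM)

- Overall: substrate + partner -> target.
- Constant volume, constant temperature.
- The analysis sees a species whether free or bound.
- "The second partner" is partner.
- An order is taken over about fifteen percent of the charge, up and down.

- the power of [partner] that the first rate follows, about the charge of the Friday's run; measure it at two percent of substrate made into target
- the power of [substrate] that the first rate follows, about the charge of the Friday's run; measure it at two percent of substrate made into target (one fixed amount of target, the same in the runs compared)
- target in the Saturday's run at 95 min, as a share of the substrate charged

I read the ladder rung by rung. First comes the multiplying of target: Friday's flask goes from 1.04% of its substrate at 19 min to 11.9% at 38 min, and a rate proportional to target integrates to an exponential, which gives from these two readings a doubling time of 5.41 min. Next come the plateaus. Monday's flask holds 100% of its partner charge as target at 57 min, so there partner is the limiting reagent. Wednesday's flask stands at 56.8% of its substrate at 57 min and 57.4% at 95 min. Friday's flask stands lower, at 37.7% at 95 min. Lowest on the ladder is Sunday's flask, with 1.80% at 95 min.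

Friday's flask slows with 52.9% of its partner still unused, so I assume that substrate also leaves by a first-order loss, racing a growth proportional to target. Dividing one rate by the other removes time, and the closed integral says that the share of substrate lost equals a ratio of the two rate constants, falling as partner rises, times the logarithm of target's total multiplication. That logarithm changes slowly, so I treat it as constant and call the share of the substrate charge that is not target at 95 min the toll, which in Friday's flask is 62.3% and in Wednesday's 42.6%. Between these two flasks, with equal substrate, the toll falls as partner to the power 0.536. For Saturday's flask, also with equal substrate, that gives a toll of 22.8%, and so my 77.2% of target at 95 min, a time far longer than the doubling time. I make no reckoning of the orders.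

The forecast says 0.8 (from 0.5 to 1.2) in partner, 2.3 (from 1.6 to 3) in substrate, and 73% (from 62% to 83%) for Saturday's flask, on the ground that “Excess partner extrapolates to a stall”. Its Saturday figure stands below mine.

The flask gives orders of 0.92 in partner and 1.5 in substrate, and 76.5% in Saturday's flask.

    substrate → intermediate (0.01902 /min)
    intermediate + partner → target (0.07980 /M/min)
    intermediate → side product (0.2166 /min)
    substrate + partner + target → 2 target (109.2 /M²/min)
    2 partner ⇌ idle reagent dimer, settled at all times (30.90 /M)

The order in substrate lies below the forecast's, and at the common small amount of target Monday's rate is 4.0 times Friday's. Saturday's toll comes to 23.5% against my 22.8%. In Monday's flask, with Friday's partner charge, Friday's toll counted on the larger substrate charge is 20.8%, leaving room for 79.2%. The partner charge is the lower ceiling at 26.7% of that substrate. In Monday's flask target stands at a quarter of that same charge at 18.8 min.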